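- We take a small charge, c(substrate) 0.40 M and c(partner) 0.520 M, and keep a material balance on the substrate, in percent of what was charged; the ash run is this very flask, read up to 4.00 d.

| setting | ash | flask |
|---|---|---|
| substrate | 0.40 M | 0.40 M |
| partner | 0.52 M | 0.520 M |
| remark | the very flask that is asked about, followed so far |  |
| time |  | 10 d |

ash run (percent of the substrate charged)

| time / d | side product A / % | target / % | substrate / % |
|---|---|---|---|
| 0.333 | 3.3 | 2.6 | 66.7 |
| 0.500 | 7.4 | 8.3 | 55.6 |
| 0.833 | 13.1 | 17.5 | 36.7 |
| 1.67 | 20.4 | 32.5 | 14.3 |
| 2.50 | 23.8 | 40.2 | 6.7 |
| 4.00 | 22.7 | 44.9 | 2.8 |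

(scatter of a reading: 1 percentage point)

- a species is counted by the substrate in it: one side product B counts as two
- steps under discussion: substrate <-> intermediate A; substrate -> intermediate B; partner + intermediate A <-> intermediate C; intermediate A -> target; partner + intermediate B -> side product A; partner -> decomposed reagent; substrate + intermediate C -> side product B

- share of side product A in side product A plus target at 2.5 h
- share of side product A in side product A plus target at 10 d
- which of side product A and target there is more of at 10 d

- At 4.00 d the ash run books substrate 2.8 %, target 44.9 % and side product A 22.7 %, each reading with a scatter of 1 percentage point.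
- The unread remainder, what was charged minus these three entries, stands at 29.6 %; it sits in species that were not read.
- Side product A reads 23.8 % and then 22.7 %, so we freeze it, freeze the remainder too, and book the open substrate to target.
- Our books then close at 10 d with target at 47.7 %, more than side product A, and a share of side product A in the two of 32.2 %.
- The time 2.5 h lies earlier than the first reading at 0.333 d, so there we simply carry that reading's share, 55.9 %, as a loose figure.
- The forecast differs from us on both shares: it gives 70 % at 2.5 h, “so a share near 70%, though this is poorly determined”, and 30 % at 10 d, with target ahead, as we have it.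

    substrate ⇌ intermediate A (K = 1.18, k = 0.0324 h⁻¹)
    substrate → intermediate B (k = 0.0210 h⁻¹)
    partner + intermediate A ⇌ intermediate C (K = 14.3 L mol⁻¹, k = 0.0453 L mol⁻¹ h⁻¹)
    intermediate A → target (k = 0.0723 h⁻¹)
    partner + intermediate B → side product A (k = 0.237 L mol⁻¹ h⁻¹)
    partner → decomposed reagent (k = 0.0414 h⁻¹)
    substrate + intermediate C → side product B (k = 0.428 L mol⁻¹ h⁻¹)

- The flask gives shares of 50.8 % at 2.5 h and 34.4 % at 10 d, with target ahead, 47.4 % against 24.8 %. Its remainder at 10 d is 27.8 %, beside the 29.6 % read from the ash run, and it holds intermediate B at 20.2 %, side product B at 7.19 % and intermediate C at 0.428 %. The same subtraction on the neighbouring flask with 2.1 M of partner, target 35.0 % and side product A 36.9 %, leaves a remainder of 28.0 % at 10.0 d, with side product B at 22.7 % and intermediate B at 3.15 %, and that neighbouring flask's share of side product A is 51.3 %.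

The runs stem from a simulated flask from invented constants; noise was put on by code.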